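**Retrosynthetic overview**
- The strategy rests on ring A of the 2H-chromene: C8 (prenyl), C7 (OH), C6 (CO2Me) and C5 (arylethyl) carry exactly the substituents of C3, C4, C5 and C6 of a 4-oxygenated 2-pyrone-5-carboxylate, so only C8a and C4a have to be added.
- Ring B (pyran) is cut last at O1–C2 and C4–C4a: the O8a phenol, whose only free ortho carbon is C4a, plus 3-methylbut-2-enal.
- Ring A is cut at C4a–C5 and C8–C8a: inverse-demand [4+2] of a fully substituted pyrone with a ketene bis(silyl) acetal, then loss of CO2 and silanol.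
- The pyrone comes from a keto ester (acetoacetate dianion plus a benzylic bromide) and malonyl dichloride, followed by C3-prenylation and O-protection.
- Order of ring formation: pyrone ring, then ring A out of the pyrone, then ring B.

Key step: step 9

Remark on the chemistry: the target has no stereocentre, so no step has to set configuration. Ring positions are given in chromene numbering (O1, C2, C3, C4, C4a, C5 to C8, C8a). TBS = tert-butyldimethylsilyl, MOM = methoxymethyl.

Step 1
Reactants: 1 4-hydroxybenzyl alcohol
Product: 2 tert-butyl{[4-(tert-butyldimethylsilyloxy)phenyl]methoxy}dimethylsilane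
Conditions: TBSCl (2.3 equiv), imidazole (4.5 equiv), DMF, 0 °C to rt
Reagents that add atoms: tert-butyldimethylsilyl chloride (TBSCl), CC(C)(C)[Si](C)(C)Cl
Why: Exhaustive imidazole-promoted silylation (standard silyl ether formation) caps the phenol and the primary alcohol in one operation.

Step 2
Reactants: 2 tert-butyl{[4-(tert-butyldimethylsilyloxy)phenyl]methoxy}dimethylsilane
Product: 3 4-(tert-butyldimethylsilyloxy)benzyl bromide
Conditions: Ph3PBr2 (1.1 equiv), CH2Cl2, 0 °C to rt; short silica plug, used at once
Reagents that add atoms: triphenylphosphine dibromide, BrP(Br)(c1ccccc1)(c1ccccc1)c1ccccc1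
Why: Known conversion of alkyl silyl ethers into bromides by Ph3PBr2: the benzylic ether oxygen is phosphonylated with loss of silyl bromide and bromide displaces Ph3PO at the activated benzylic carbon (SN2), whereas the aryl silyl ether offers no carbon for substitution and should stay.

Step 3
Reactants: 4 methyl acetoacetate; 3 4-(tert-butyldimethylsilyloxy)benzyl bromide
Product: 6 methyl 5-[4-(tert-butyldimethylsilyloxy)phenyl]-3-oxopentanoate, via methyl acetoacetate sodium lithium dianion 5 (not isolated)
Conditions: NaH (1.1 equiv), THF, 0 °C; n-BuLi (1.05 equiv), 0 °C; then 3 (0.9 equiv), 0 °C to rt; 1 M HCl quench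
Reagents that add atoms: none
Why: Weiler dianion alkylation: the more basic terminal carbanion of the dianion reacts at the gamma carbon with the reactive benzylic bromide, and the aryl silyl ether is inert to the enolate.

Step 4
Reactants: 6 methyl 5-[4-(tert-butyldimethylsilyloxy)phenyl]-3-oxopentanoate; 7 malonyl dichloride
Product: 9 methyl 6-{2-[4-(tert-butyldimethylsilyloxy)phenyl]ethyl}-4-hydroxy-2-oxo-2H-pyran-5-carboxylate, via C2-malonylated keto ester acid chloride 8 (not isolated)
Conditions: 7 (1.0 equiv), CH2Cl2, 0 °C to 40 °C, slow N2 sweep to carry off HCl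
Reagents that add atoms: none
Why: Known malonyl dichloride annulation of beta-keto esters to 4-hydroxy-2-pyrone-5-carboxylates: C-acylation of the keto ester at C2 by one acid chloride and O-acylation of the ketone enol by the other close the lactone, and an aryl silyl ether is the most acid-tolerant kind of silyl ether.

Step 5
Reactants: 9 methyl 6-{2-[4-(tert-butyldimethylsilyloxy)phenyl]ethyl}-4-hydroxy-2-oxo-2H-pyran-5-carboxylate; 10 prenyl acetate (3-methylbut-2-en-1-yl acetate)
Product: 11 methyl 6-{2-[4-(tert-butyldimethylsilyloxy)phenyl]ethyl}-4-hydroxy-3-(3-methylbut-2-en-1-yl)-2-oxo-2H-pyran-5-carboxylate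
Conditions: 10 (1.05 equiv), Pd(PPh3)4 (5 mol %), Et3N (1.1 equiv), THF, 50 °C
Reagents that add atoms: none
Why: Tsuji–Trost allylation, known for C3 of 4-hydroxy-2-pyrones: the soft C3 carbon of the pyronate attacks the unsubstituted terminus of the (1,1-dimethylallyl)palladium cation formed from zerovalent palladium and prenyl acetate, and any O-prenyl ether formed first is itself an allylic electrophile and is funnelled to the C-prenyl product.

Step 6
Reactants: 11 methyl 6-{2-[4-(tert-butyldimethylsilyloxy)phenyl]ethyl}-4-hydroxy-3-(3-methylbut-2-en-1-yl)-2-oxo-2H-pyran-5-carboxylate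
Product: 12 methyl 6-{2-[4-(tert-butyldimethylsilyloxy)phenyl]ethyl}-4-(methoxymethoxy)-3-(3-methylbut-2-en-1-yl)-2-oxo-2H-pyran-5-carboxylate
Conditions: MOMCl (1.5 equiv), i-Pr2NEt (2 equiv), CH2Cl2, 0 °C to rt
Reagents that add atoms: chloromethyl methyl ether (MOMCl), COCCl
Why: Standard methoxymethylation: the hard electrophile alkylates the acidic 4-oxygen of the ammonium pyronate, while C-alkylation at the already substituted C3 would have to build a quaternary carbon.

Step 7
Reactants: 13 acetic acid
Product: 14 tert-butyldimethylsilyl acetate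
Conditions: TBSCl (1.0 equiv), Et3N (1.1 equiv), CH2Cl2, 0 °C to rt; filtration, distillation
Reagents that add atoms: tert-butyldimethylsilyl chloride (TBSCl), CC(C)(C)[Si](C)(C)Cl
Why: Silyl ester formation by O-silylation of triethylammonium acetate.

Step 8
Reactants: 14 tert-butyldimethylsilyl acetate
Product: 16 1,1-bis(tert-butyldimethylsilyloxy)ethene, via lithium enolate of silyl acetate 15 (not isolated)
Conditions: LiN(i-Pr)2 (1.1 equiv), THF, −78 °C; TBSCl (1.1 equiv), DMPU, −78 °C to rt; pentane, filtration, bulb-to-bulb distillation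
Reagents that add atoms: tert-butyldimethylsilyl chloride (TBSCl), CC(C)(C)[Si](C)(C)Cl
Why: Standard silyl ketene acetal formation: kinetic enolization of the ester by the lithium amide and O-silylation of the enolate in the presence of DMPU, the bulky silyl group disfavouring C-silylation.

Step 9
Reactants: 12 methyl 6-{2-[4-(tert-butyldimethylsilyloxy)phenyl]ethyl}-4-(methoxymethoxy)-3-(3-methylbut-2-en-1-yl)-2-oxo-2H-pyran-5-carboxylate; 16 1,1-bis(tert-butyldimethylsilyloxy)ethene
Product: 19 methyl 4-(tert-butyldimethylsilyloxy)-6-{2-[4-(tert-butyldimethylsilyloxy)phenyl]ethyl}-2-(methoxymethoxy)-3-(3-methylbut-2-en-1-yl)benzoate, via bridged lactone cycloadduct 17 (not isolated), via cyclohexadiene bis(silyl) ketal 18 (not isolated)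
Conditions: 16 (5 equiv), mesitylene, sealed silylated tube, 150 °C (alternative activation: 12 kbar, CH2Cl2, 40 °C); filtration through Et3N-deactivated silica
Reagents that add atoms: none
Why: Proposed new method: the pyrone serves as an electron-poor diene whose C6 is the beta carbon of the C5 ester and the delta carbon of the lactone carbonyl, so the nucleophilic CH2 of 16 should bond there first (future C4a–C5) and the developing bis(silyloxy)carbenium carbon should then be captured by pyrone C3 (future C8–C8a). Ring A is thereby closed by [4+2] cycloaddition across the diene termini, concerted but asynchronous or stepwise through the zwitterion (Michael addition, then six-membered closure of the lactone dienolate carbon onto the oxocarbenium ion), as the carbocycle of the 2-oxabicyclo[2.2.2]octenone 17. Retro-[4+2] loss of CO2 from 17 should give cyclohexadiene 18, and elimination of tert-butyldimethylsilanol across its CH2–C(OSi)2 bond aromatizes it, which makes the sequence irreversible. The closest known reaction type is the inverse-electron-demand Diels–Alder, decarboxylation and elimination sequence of ester-bearing 2-pyrones (coumalates, 3-carbomethoxy-2-pyrones) with ketene acetals to alkoxybenzoates; a fully substituted diene carrying a 4-alkoxy donor has not been shown, and because both features slow the addition the acetal is used in excess at high temperature or pressure. The two bridgehead stereocentres of 17 are transient and vanish on aromatization, so no stereocontrol is needed. Only regioselectivity is required, and matched polarity secures it: C6 is more electrophilic and less hindered than the donor-substituted C4, so CH2 goes to C6 and the acetal carbon to C3, which places the new silyloxy carbon C8a next to the prenyl-bearing C8 and para to the ester.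

Step 10
Reactants: 19 methyl 4-(tert-butyldimethylsilyloxy)-6-{2-[4-(tert-butyldimethylsilyloxy)phenyl]ethyl}-2-(methoxymethoxy)-3-(3-methylbut-2-en-1-yl)benzoate
Product: 20 methyl 4-hydroxy-6-[2-(4-hydroxyphenyl)ethyl]-2-(methoxymethoxy)-3-(3-methylbut-2-en-1-yl)benzoate
Conditions: Bu4NF (2.4 equiv), AcOH (2.4 equiv), THF, 0 °C to rt
Reagents that add atoms: none
Why: Standard fluoride desilylation through pentacoordinate silicon frees both phenols, and the acetic acid buffer keeps the phenoxides from touching the methyl ester or the MOM acetal.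

Step 11
Reactants: 20 methyl 4-hydroxy-6-[2-(4-hydroxyphenyl)ethyl]-2-(methoxymethoxy)-3-(3-methylbut-2-en-1-yl)benzoate; 21 3-methylbut-2-enal
Product: 23 methyl 5-[2-(4-hydroxyphenyl)ethyl]-7-(methoxymethoxy)-2,2-dimethyl-8-(3-methylbut-2-en-1-yl)-2H-chromene-6-carboxylate, via ortho-quinone methide 22 (not isolated)
Conditions: 21 (3 equiv), ethylenediammonium diacetate (20 mol %), toluene, 110 °C
Reagents that add atoms: none
Why: Known amine-salt-catalysed chromene synthesis from phenols and enals (C-alkylation at C4a, dehydration to the ortho-quinone methide, oxa-6π electrocyclization): C4a is the only free ortho carbon of the O8a phenol and is activated ortho and para by O8a and O7, the doubly ortho-substituted ester is twisted out of conjugation, and the para-alkyl phenol of the side chain lacks the resorcinol-type activation this condensation needs.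

Step 12
Reactants: 23 methyl 5-[2-(4-hydroxyphenyl)ethyl]-7-(methoxymethoxy)-2,2-dimethyl-8-(3-methylbut-2-en-1-yl)-2H-chromene-6-carboxylate
Product: 24 methyl 7-hydroxy-5-[2-(4-hydroxyphenyl)ethyl]-2,2-dimethyl-8-(3-methylbut-2-en-1-yl)-2H-chromene-6-carboxylate (CNP0133674.0)
Conditions: HCl (0.5 M) in MeOH/THF, rt
Reagents that add atoms: none
Why: Acid-catalysed acetal exchange with methanol (MOM removal) is fast for the ester-chelated ortho oxygen, and the freed O7 phenol is held in a hydrogen bond to the ester, which disfavours acid cyclization onto the neighbouring prenyl group or the chromene.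

**Compound list**
1 | 4-hydroxybenzyl alcohol | OCc1ccc(O)cc1 | starting material
2 | tert-butyl{[4-(tert-butyldimethylsilyloxy)phenyl]methoxy}dimethylsilane | CC(C)(C)[Si](C)(C)OCc1ccc(O[Si](C)(C)C(C)(C)C)cc1 | intermediate
3 | 4-(tert-butyldimethylsilyloxy)benzyl bromide | BrCc1ccc(O[Si](C)(C)C(C)(C)C)cc1 | intermediate
4 | methyl acetoacetate | COC(=O)CC(C)=O | starting material
5 | methyl acetoacetate sodium lithium dianion | [Na+].[Li+].COC(=O)[CH-]C(=O)[CH2-] | intermediate (not isolated)
6 | methyl 5-[4-(tert-butyldimethylsilyloxy)phenyl]-3-oxopentanoate | COC(=O)CC(=O)CCc1ccc(O[Si](C)(C)C(C)(C)C)cc1 | intermediate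
7 | malonyl dichloride | O=C(Cl)CC(=O)Cl | starting material
8 | methyl 2-(3-chloro-3-oxopropanoyl)-5-[4-(tert-butyldimethylsilyloxy)phenyl]-3-oxopentanoate (enolizable, configurationally labile) | COC(=O)C(C(=O)CC(Cl)=O)C(=O)CCc1ccc(O[Si](C)(C)C(C)(C)C)cc1 | intermediate (not isolated)
9 | methyl 6-{2-[4-(tert-butyldimethylsilyloxy)phenyl]ethyl}-4-hydroxy-2-oxo-2H-pyran-5-carboxylate | COC(=O)C1=C(CCc2ccc(O[Si](C)(C)C(C)(C)C)cc2)OC(=O)C=C1O | intermediate
10 | prenyl acetate (3-methylbut-2-en-1-yl acetate) | CC(C)=CCOC(C)=O | starting material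
11 | methyl 6-{2-[4-(tert-butyldimethylsilyloxy)phenyl]ethyl}-4-hydroxy-3-(3-methylbut-2-en-1-yl)-2-oxo-2H-pyran-5-carboxylate | COC(=O)C1=C(CCc2ccc(O[Si](C)(C)C(C)(C)C)cc2)OC(=O)C(CC=C(C)C)=C1O | intermediate
12 | methyl 6-{2-[4-(tert-butyldimethylsilyloxy)phenyl]ethyl}-4-(methoxymethoxy)-3-(3-methylbut-2-en-1-yl)-2-oxo-2H-pyran-5-carboxylate | COCOC1=C(CC=C(C)C)C(=O)OC(CCc2ccc(O[Si](C)(C)C(C)(C)C)cc2)=C1C(=O)OC | intermediate
13 | acetic acid | CC(=O)O | starting material
14 | tert-butyldimethylsilyl acetate | CC(=O)O[Si](C)(C)C(C)(C)C | intermediate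
15 | lithium 1-(tert-butyldimethylsilyloxy)ethenolate | [Li+].[O-]C(=C)O[Si](C)(C)C(C)(C)C | intermediate (not isolated)
16 | 1,1-bis(tert-butyldimethylsilyloxy)ethene | C=C(O[Si](C)(C)C(C)(C)C)O[Si](C)(C)C(C)(C)C | intermediate
17 | methyl 8,8-bis(tert-butyldimethylsilyloxy)-1-{2-[4-(tert-butyldimethylsilyloxy)phenyl]ethyl}-5-(methoxymethoxy)-4-(3-methylbut-2-en-1-yl)-3-oxo-2-oxabicyclo[2.2.2]oct-5-ene-6-carboxylate (racemate; the relative configuration of the two bridgeheads is fixed by the bridge) | COC(=O)C1=C(OCOC)C2(CC=C(C)C)C(=O)OC1(CCc3ccc(O[Si](C)(C)C(C)(C)C)cc3)CC2(O[Si](C)(C)C(C)(C)C)O[Si](C)(C)C(C)(C)C | intermediate (not isolated)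
18 | methyl 4,4-bis(tert-butyldimethylsilyloxy)-2-{2-[4-(tert-butyldimethylsilyloxy)phenyl]ethyl}-6-(methoxymethoxy)-5-(3-methylbut-2-en-1-yl)cyclohexa-1,5-diene-1-carboxylate | COC(=O)C1=C(CCc2ccc(O[Si](C)(C)C(C)(C)C)cc2)CC(O[Si](C)(C)C(C)(C)C)(O[Si](C)(C)C(C)(C)C)C(CC=C(C)C)=C1OCOC | intermediate (not isolated)
19 | methyl 4-(tert-butyldimethylsilyloxy)-6-{2-[4-(tert-butyldimethylsilyloxy)phenyl]ethyl}-2-(methoxymethoxy)-3-(3-methylbut-2-en-1-yl)benzoate | COCOc1c(CC=C(C)C)c(O[Si](C)(C)C(C)(C)C)cc(CCc2ccc(O[Si](C)(C)C(C)(C)C)cc2)c1C(=O)OC | intermediate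
20 | methyl 4-hydroxy-6-[2-(4-hydroxyphenyl)ethyl]-2-(methoxymethoxy)-3-(3-methylbut-2-en-1-yl)benzoate | COCOc1c(CC=C(C)C)c(O)cc(CCc2ccc(O)cc2)c1C(=O)OC | intermediate
21 | 3-methylbut-2-enal | CC(C)=CC=O | starting material
22 | methyl 2-[2-(4-hydroxyphenyl)ethyl]-6-(methoxymethoxy)-5-(3-methylbut-2-en-1-yl)-3-[(Z)-3-methylbut-2-en-1-ylidene]-4-oxocyclohexa-1,5-diene-1-carboxylate | COCOC1=C(CC=C(C)C)C(=O)/C(=C\C=C(C)C)C(CCc2ccc(O)cc2)=C1C(=O)OC | intermediate (not isolated)
23 | methyl 5-[2-(4-hydroxyphenyl)ethyl]-7-(methoxymethoxy)-2,2-dimethyl-8-(3-methylbut-2-en-1-yl)-2H-chromene-6-carboxylate | COCOc1c(CC=C(C)C)c2OC(C)(C)C=Cc2c(CCc3ccc(O)cc3)c1C(=O)OC | intermediate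
24 | methyl 7-hydroxy-5-[2-(4-hydroxyphenyl)ethyl]-2,2-dimethyl-8-(3-methylbut-2-en-1-yl)-2H-chromene-6-carboxylate (CNP0133674.0) | COC(=O)c1c(O)c(CC=C(C)C)c2c(c1CCc1ccc(O)cc1)C=CC(C)(C)O2 | target

**Step count**
Total: 12 steps. Longest linear sequence: 10 steps (steps 1 to 6, then 9 to 12); the ketene acetal branch (steps 7 and 8) joins at step 9.

**Steps most likely to fail**

1. Step 9. The cycloaddition may be too slow for the fully substituted, donor-bearing diene. Thermal decay of the ketene acetal (hydrolysis, oxygen-to-carbon silyl shift), or conjugate addition followed by silyl transfer and lactone opening, could then outrun ring closure. The fallback takes ring A from an existing benzene ring and sets out from bromide 3. Commercial methyl 2,4-dihydroxy-6-methylbenzoate F1 is C-prenylated between its two oxygens with prenyl bromide (NaH, toluene; ortho C-alkylation of the phenoxide, with the 5-prenyl isomer removed by chromatography) to methyl 2,4-dihydroxy-6-methyl-3-(3-methylbut-2-en-1-yl)benzoate F2. The free, non-chelated 4-hydroxyl is silylated (TBSCl, imidazole, CH2Cl2) to methyl 4-(tert-butyldimethylsilyloxy)-2-hydroxy-6-methyl-3-(3-methylbut-2-en-1-yl)benzoate F3. The chelated 2-hydroxyl is then methoxymethylated (MOMCl, i-Pr2NEt, CH2Cl2, 40 °C) to methyl 4-(tert-butyldimethylsilyloxy)-2-(methoxymethoxy)-6-methyl-3-(3-methylbut-2-en-1-yl)benzoate F4. Lateral deprotonation of the ortho-methyl group of this ortho-toluate with LiN(i-Pr)2 (THF, −78 °C) and alkylation of the benzylic anion with 3 should return the route at 19.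

2. Step 4. The HCl released may strip the aryl silyl ether, and the product pyrone may be annulated a second time at C3 and O4 by the bifunctional acid chloride. The fallback builds the same pyrone stepwise without a free mineral acid or a bis-electrophile and sets out from keto ester 6. Its magnesium chelate (MgCl2, pyridine, CH2Cl2, 0 °C) is C-acylated with methyl 3-chloro-3-oxopropanoate to dimethyl 2-{3-[4-(tert-butyldimethylsilyloxy)phenyl]propanoyl}-3-oxopentanedioate F5. Lactonization of the ketone enol onto the remote ester with loss of methanol (toluene, 110 °C) should then return the route at 9.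

3. Step 11. C-alkylation at C4a may be sluggish for a phenol deactivated by the para ester, leaving room for reaction at the second phenol or self-condensation of the enal. The fallback forms ring B by sigmatropic rearrangement in place of condensation and sets out from 20. The more acidic O8a phenol (para to the ester) is alkylated selectively with one equivalent of 3-chloro-3-methylbut-1-yne (CuCl2·2H2O cat., DBU, MeCN, 0 °C) to methyl 6-[2-(4-hydroxyphenyl)ethyl]-2-(methoxymethoxy)-3-(3-methylbut-2-en-1-yl)-4-[(2-methylbut-3-yn-2-yl)oxy]benzoate F6. Heating F6 in xylene at 140 °C should bring about aromatic propargyl Claisen rearrangement to C4a (the only free ortho carbon), 1,5-hydrogen shift and oxa-6π electrocyclization, returning the route at 23.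

**Further compounds**
F1 | step 9 | methyl 2,4-dihydroxy-6-methylbenzoate | COC(=O)c1c(C)cc(O)cc1O
F2 | step 9 | methyl 2,4-dihydroxy-6-methyl-3-(3-methylbut-2-en-1-yl)benzoate | COC(=O)c1c(C)cc(O)c(CC=C(C)C)c1O
F3 | step 9 | methyl 4-(tert-butyldimethylsilyloxy)-2-hydroxy-6-methyl-3-(3-methylbut-2-en-1-yl)benzoate | COC(=O)c1c(C)cc(O[Si](C)(C)C(C)(C)C)c(CC=C(C)C)c1O
F4 | step 9 | methyl 4-(tert-butyldimethylsilyloxy)-2-(methoxymethoxy)-6-methyl-3-(3-methylbut-2-en-1-yl)benzoate | COC(=O)c1c(C)cc(O[Si](C)(C)C(C)(C)C)c(CC=C(C)C)c1OCOC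
F5 | step 4 | dimethyl 2-{3-[4-(tert-butyldimethylsilyloxy)phenyl]propanoyl}-3-oxopentanedioate | COC(=O)CC(=O)C(C(=O)OC)C(=O)CCc1ccc(O[Si](C)(C)C(C)(C)C)cc1
F6 | step 11 | methyl 6-[2-(4-hydroxyphenyl)ethyl]-2-(methoxymethoxy)-3-(3-methylbut-2-en-1-yl)-4-[(2-methylbut-3-yn-2-yl)oxy]benzoate | COCOc1c(CC=C(C)C)c(OC(C)(C)C#C)cc(CCc2ccc(O)cc2)c1C(=O)OC
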